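## Analysis of the target

Target 15 is a depside: two benzene rings joined by a single aryl ester and no other ring. Ring A is a 2,4-dimethoxy-6-propylbenzoyl unit, with the ester carbonyl on C1, methoxy groups on C2 and C4, and propyl on C6. Ring B is olivetolic acid (C1 carboxyl, C2 hydroxyl, C6 pentyl) acylated on the C4 oxygen. There are no stereocentres and no double-bond geometry to control, so the whole problem is one of regiochemistry and chemoselectivity. The sensitive groups are the aryl ester between the rings, which hydroxide or alkoxide would cleave, and the ring B 2-hydroxybenzoic acid, whose electron-rich ring makes it prone to decarboxylation on heating or in strong acid. Three things make the synthesis hard. The ring A carbonyl is flanked by two ortho substituents and is therefore hindered toward acylation. Only one of the two ring B phenols may be esterified, while the carboxyl must end up free. Ring A carries propyl, carboxyl and methoxy on three contiguous carbons, a pattern that deprotonation of the symmetrical propyl-dimethoxyarene would not give, because the metal would go between the two methoxy groups. The strategy rests on that contiguous triad: ring A C6 (propyl) and C1 (carboxyl carbon) are neighbours, with the C2 methoxy on the other side of C1. This is the pattern left when a carbon nucleophile and then an electrophile add across the C6–C1 triple bond of 3,5-dimethoxybenzyne.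

## Retrosynthetic reasoning

**15 to 14.** The last bond cut is the O–CH2 bond of a benzyl ester on the ring B carboxyl. The carboxyl has to be masked during esterification, otherwise it would be activated along with the ring A acid. A benzyl ester is chosen because hydrogenolysis is neutral and leaves the depside ester, the methyl ethers and the decarboxylation-prone acid alone. An alkyl ester that needs hydroxide or strong acid for removal would put exactly those groups at risk.

**14 to 9 and 12.** The acyl carbon–oxygen bond of the depside ester is cut. It is the only bond between the rings, so the molecule falls into two halves of similar size, acid 9 and phenol 12, and the route becomes convergent. The forward reaction must acylate with a di-ortho-substituted benzoic acid and must reach only the C4 hydroxyl of 12. Both demands are met by mixed anhydride 13. Its aroyl group ionizes readily because the ortho and para methoxy groups stabilize positive charge at the carbonyl carbon. The C2 hydroxyl of 12 is tied up in a hydrogen bond to the neighbouring ester carbonyl and is crowded by it.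

**12 to 10.** The benzyl O–C bond is cut back to olivetolic acid 10, which supplies all of ring B with its substituents in place. The forward reaction only has to alkylate carboxylate 11 and leave the two phenols untouched, which the gap in acidity between carboxyl and phenol allows.

**9 to 2, 3 and 4.** Two neighbouring bonds of ring A are cut in one operation: C6–propyl and C1–carboxyl. They are cut there because these substituents sit on adjacent carbons with a methoxy beside the carboxyl-bearing one, the signature of nucleophile-then-electrophile addition to an alkoxy aryne. Backwards, acid 9 comes from carboxylate 8, 8 from arylmagnesium 7 and carbon dioxide 4, 7 from aryne 6 and Grignard reagent 3, 6 from arylmagnesium 5, and 5 from iodide 2 and a first equivalent of 3. What is gained is two carbon–carbon bonds and the final oxidation and methylation state of ring A in a single step. The forward reaction has to deliver propyl to the aryne carbon remote from the flanking methoxy, so that the metal, and then the carboxyl, end up next to oxygen.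

**2 to 1.** The carbon–iodine bond is cut back to bromide 1. Iodine is placed ortho to bromine so that halogen–metal exchange puts the metal on a defined carbon next to a leaving group. The forward reaction is an electrophilic iodination at the position that is para to one methoxy and ortho to the other. In 1 the two such positions are equivalent.

## Alternatives that were turned down

**Alternative 1:** The disconnection is the ring B C1–C6 bond. Ring B would be assembled from the dioxinone-masked tetraketide A2 (2,2-dimethyl-6-(2,4-dioxononyl)-4H-1,3-dioxin-4-one). In the key step an amine base forms the dienolate of A2, the dioxinone C5 attacks the pentyl ketone, and dehydration aromatizes the ring to benzodioxinone A1 (7-hydroxy-2,2-dimethyl-5-pentyl-4H-1,3-benzodioxin-4-one).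

- For it: A1 has the carboxyl and the C2 oxygen locked in one acetonide and exactly one free phenol, at the position that must carry the depside ester. On the question of which hydroxyl is acylated it is therefore stronger than the chosen route, which relies on hydrogen bonding to tell the two phenols of 12 apart.
- Against it: the ring it builds is the ring that 10 already supplies in one purchase, and A2 itself needs several steps. Ring A, whose congested propyl/carboxyl/methoxy triad is the real structural problem, is left unsolved. After esterification the acetonide has to be opened to the free acid by an oxygen nucleophile, and nothing in the structure clearly favours attack at the dioxinone carbonyl over the depside ester, since both are di-ortho-substituted aryl esters.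
- Comparison: the chosen strategy gives up the built-in site control but gains a neutral final deprotection, and it spends its bond-forming step on ring A.

**Alternative 2:** The disconnection is the depside acyl–oxygen bond together with the ring A C1–C6 bond. In the key step diketo-dioxinone A4 (2,2-dimethyl-6-(2,4-dioxoheptyl)-4H-1,3-dioxin-4-one) is heated with phenol A1. A4 loses its ketal carbonyl component to give acylketene A5 (3,5,7-trioxodec-1-en-1-one), the O–H of A1 adds to A5, and mild base closes ring A by aldol condensation and dehydration. The product is A3 (2,2-dimethyl-4-oxo-5-pentyl-4H-1,3-benzodioxin-7-yl 2,4-dihydroxy-6-propylbenzoate).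

- For it: the ester bond is made while the acyl carbon is an unhindered ketene, so the steric problem of esterifying a di-ortho-substituted benzoic acid never arises. On that point it is stronger than the chosen route, which has to rely on acylium-type activation. It also forms the link and ring A in one flask.
- Against it: A3 carries ring A as the free 2,4-diol, so both hydroxyls, one of them chelated to the ester carbonyl, must then be methylated with base in the presence of the aryl ester. The acetonide opening problem of alternative 1 remains. A phenol is a modest trap for A5, which carries its own 1,3-diketone and can cyclize on itself. Both A1 and A4 need separate preparation.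
- Comparison: the chosen strategy has the methyl ethers in place from the first step and reaches the target in five steps.

**Alternative 3:** The disconnection is the ring A C1–C2 and C5–C6 bonds. In the key step aryl ynoate A7 (2,2-dimethyl-4-oxo-5-pentyl-4H-1,3-benzodioxin-7-yl hex-2-ynoate) and diene A8 (1,1-dimethoxy-3-(trimethylsilyloxy)buta-1,3-diene) undergo a Diels–Alder reaction. Loss of one alkoxy group as the alcohol and of the silyl group then aromatizes the adduct to A6 (2,2-dimethyl-4-oxo-5-pentyl-4H-1,3-benzodioxin-7-yl 4-hydroxy-2-methoxy-6-propylbenzoate).

- For it: the polarity match of the ketene-acetal terminus of A8 with the ynoate fixes the ring A pattern, methoxy beside the carboxyl carbon and propyl on the other side. The ester bond is again formed on an unhindered acid, and the C2 methoxy arrives with the diene. On these points it equals alternative 2 and is stronger than the chosen route at the esterification.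
- Against it: a β-alkyl alkynoate is a sluggish dienophile, and at the temperatures it needs A8 is likely to decompose, or to add in an open-chain conjugate or acyl-transfer mode to the activated aryl ester. The C4 hydroxyl of ring A emerges free and needs a separate methylation. The acetonide must still be opened next to the depside ester.
- Comparison: the chosen strategy needs no adjustment of ring A after it is formed, and its ring A chemistry is two steps from a purchasable bromide.

Key step: step 2

Assumption: compounds 1, 3 (as a THF solution), 4 and 10 are taken as purchasable; the target has no stereocentre, so no configuration has to be set.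

## Route

Step 1
Reactants: 1 (1-bromo-3,5-dimethoxybenzene)
Product: 2 1-bromo-2-iodo-3,5-dimethoxybenzene
Conditions: NIS (1.05 equiv), MeCN, 0 °C → rt, dark
Reagents that add atoms: N-iodosuccinimide, O=C1CCC(=O)N1I
Why: Electrophilic aromatic iodination; the two equivalent positions ortho to bromine are para to one methoxy and ortho to the other and are less crowded than the position between the two methoxy groups, so one mono-iodide should dominate, and a slight excess of reagent only should limit di-iodination.

Step 2
Reactants: 2 (1-bromo-2-iodo-3,5-dimethoxybenzene); 3 (propylmagnesium chloride); 4 (carbon dioxide)
Product: 9 2,4-dimethoxy-6-propylbenzoic acid, via 2-bromo-4,6-dimethoxyphenylmagnesium chloride 5 (not isolated), via 3,5-dimethoxybenzyne 6 (not isolated), via 2,4-dimethoxy-6-propylphenylmagnesium chloride 7 (not isolated), via chloromagnesium 2,4-dimethoxy-6-propylbenzoate 8 (not isolated)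
Conditions: PrMgCl (3 equiv), LiCl (3 equiv), THF, −20 °C → rt, then 50 °C; cool to −20 °C, CO2 (g), → rt; 1 M HCl
Reagents that add atoms: none
Why: Iodine–magnesium exchange of 2 with 3, driven by the greater stability of the aryl carbanion and helped by the ortho bromine and the chelating ortho methoxy, should give 5 and 1-iodopropane; on warming, 5 loses MgBrCl by beta-elimination, bromide being far the better leaving group than methoxide, and gives aryne 6. A second equivalent of 3 adds across the strained triple bond to give 7, CO2 inserts into the carbon–magnesium bond to give 8, and HCl releases 9. The closest known reaction type is the tandem sequence in which an ortho-dihaloarene is treated with excess Grignard or organolithium reagent, the aryne takes up the carbon nucleophile and the new arylmetal is quenched with an electrophile, as practised for 6-alkyl-2-methoxybenzoic acids. No ring is closed and no stereocentre is formed. The selectivity needed is attack of propyl at the aryne carbon meta to the flanking methoxy: the C–O bond withdraws electron density through the sigma framework and distorts the aryne so that this carbon is the more electrophilic one, and the charge that builds up on the carbon next to oxygen is stabilized by induction and by coordination of magnesium to the methoxy oxygen. The second methoxy, para to the carbanionic carbon, exerts only a weak opposite inductive bias that the adjacent methoxy outweighs. The position of iodine in 2 fixes where the metal first sits, so no arylmagnesium forms between the two methoxy groups, and the excess of 3 keeps the stationary concentration of 6 low, which should suppress addition of 5 or 7 to the aryne.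

Step 3
Reactants: 10 (olivetolic acid, 2,4-dihydroxy-6-pentylbenzoic acid)
Product: 12 benzyl 2,4-dihydroxy-6-pentylbenzoate, via potassium 2,4-dihydroxy-6-pentylbenzoate 11 (not isolated)
Conditions: KHCO3 (1.1 equiv), BnBr (1.05 equiv), DMF, rt
Reagents that add atoms: benzyl bromide, BrCc1ccccc1
Why: Carboxylate alkylation by SN2; KHCO3 deprotonates the carboxylic acid but not the phenols, so only the carboxylate is benzylated, and room temperature should avoid decarboxylation of the electron-rich salicylic acid.

Step 4
Reactants: 9 (2,4-dimethoxy-6-propylbenzoic acid); 12 (benzyl 2,4-dihydroxy-6-pentylbenzoate)
Product: 14 benzyl 4-[(2,4-dimethoxy-6-propylbenzoyl)oxy]-2-hydroxy-6-pentylbenzoate, via 2,4-dimethoxy-6-propylbenzoic trifluoroacetic anhydride 13 (not isolated)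
Conditions: 9, TFAA (2.5 equiv), toluene, 0 °C; then 12, rt; aq NaHCO3 work-up
Reagents that add atoms: none
Why: Depside esterification through a mixed trifluoroacetic anhydride; the methoxy-stabilized, di-ortho-substituted aroyl group of 13 has strong acylium character and so acylates despite hindrance, and the free C4 hydroxyl of 12 should react in preference to the C2 hydroxyl, which is hydrogen-bonded to and crowded by the benzyl ester. Any aryl trifluoroacetate formed reversibly should be cleaved in the bicarbonate work-up.

Step 5
Reactants: 14 (benzyl 4-[(2,4-dimethoxy-6-propylbenzoyl)oxy]-2-hydroxy-6-pentylbenzoate)
Product: 15 4-[(2,4-dimethoxy-6-propylbenzoyl)oxy]-2-hydroxy-6-pentylbenzoic acid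
Conditions: H2 (1 atm), 10% Pd/C, EtOAc, rt
Reagents that add atoms: none
Why: Hydrogenolysis of the benzylic C–O bond; under these neutral conditions the aryl ester, the methyl ethers and the arene rings should be untouched, and no base or heat is applied that could cleave the depside or decarboxylate the product.

## Compound list

1 | 1-bromo-3,5-dimethoxybenzene | COc1cc(Br)cc(OC)c1 | starting material
2 | 1-bromo-2-iodo-3,5-dimethoxybenzene | COc1cc(Br)c(I)c(OC)c1 | intermediate
3 | propylmagnesium chloride | CCC[Mg]Cl | starting material
4 | carbon dioxide | O=C=O | starting material
5 | 2-bromo-4,6-dimethoxyphenylmagnesium chloride | COc1cc(Br)c([Mg]Cl)c(OC)c1 | intermediate (not isolated)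
6 | 3,5-dimethoxybenzyne (1,2-didehydro-3,5-dimethoxybenzene) | COC1=CC(OC)=CC#C1 | intermediate (not isolated)
7 | 2,4-dimethoxy-6-propylphenylmagnesium chloride | CCCc1cc(OC)cc(OC)c1[Mg]Cl | intermediate (not isolated)
8 | chloromagnesium 2,4-dimethoxy-6-propylbenzoate | CCCc1cc(OC)cc(OC)c1C(=O)O[Mg]Cl | intermediate (not isolated)
9 | 2,4-dimethoxy-6-propylbenzoic acid | CCCc1cc(OC)cc(OC)c1C(=O)O | intermediate
10 | olivetolic acid (2,4-dihydroxy-6-pentylbenzoic acid) | CCCCCc1cc(O)cc(O)c1C(=O)O | starting material
11 | potassium 2,4-dihydroxy-6-pentylbenzoate | CCCCCc1cc(O)cc(O)c1C(=O)[O-].[K+] | intermediate (not isolated)
12 | benzyl 2,4-dihydroxy-6-pentylbenzoate | CCCCCc1cc(O)cc(O)c1C(=O)OCc1ccccc1 | intermediate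
13 | 2,4-dimethoxy-6-propylbenzoic trifluoroacetic anhydride | CCCc1cc(OC)cc(OC)c1C(=O)OC(=O)C(F)(F)F | intermediate (not isolated)
14 | benzyl 4-[(2,4-dimethoxy-6-propylbenzoyl)oxy]-2-hydroxy-6-pentylbenzoate | CCCCCc1cc(OC(=O)c2c(CCC)cc(OC)cc2OC)cc(O)c1C(=O)OCc1ccccc1 | intermediate
15 | 4-[(2,4-dimethoxy-6-propylbenzoyl)oxy]-2-hydroxy-6-pentylbenzoic acid | CCCCCc1cc(OC(=O)c2c(CCC)cc(OC)cc2OC)cc(O)c1C(=O)O | target

## Step count and risk

Total step count: 5. Longest linear sequence: 4 steps (steps 1, 2, 4 and 5, from 1 to 15); the ring B branch contributes step 3 before the coupling.

**Step 2 (key step).** The most likely failures are these: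

- a slow iodine–magnesium exchange with a primary alkyl Grignard reagent, so that the aryne is released while little free 3 is at hand;
- capture of aryne 6 by the arylmagnesium species 5 or 7 in place of 3, giving biaryl material;
- protonation of 7 by adventitious moisture before carboxylation.

Loss of regiocontrol in the addition is thought less likely, because the flanking methoxy polarizes the aryne strongly. Replacing the Grignard reagent by the corresponding organolithium at low temperature would be an adjustment of conditions only. The fallback proper leaves the aryne and builds ring A by classical arene chemistry, setting out from 1 and returning at 9. Kumada coupling of 1 with 3 (NiCl2(dppp) cat., THF) should give 1,3-dimethoxy-5-propylbenzene F1. Vilsmeier–Haack formylation (POCl3, DMF), which goes para to one methoxy and ortho to the alkyl group, should give 2,4-dimethoxy-6-propylbenzaldehyde F2. Pinnick oxidation (NaClO2, NaH2PO4, 2-methyl-2-butene, t-BuOH/H2O) should then give 9. This costs one more step.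

**Step 4.** The acylium-like anhydride 13 may attack a ring carbon of the very electron-rich phenol 12 (Friedel–Crafts acylation) instead of oxygen. It may also acylate both hydroxyls, or trifluoroacetyl capping of the C4 hydroxyl may stall the coupling. The fallback changes from an acid-promoted mixed anhydride to a preformed acyl chloride reacting with the phenoxide; it sets out from 9 and returns at 14. Oxalyl chloride with catalytic DMF in CH2Cl2 should convert 9 into 2,4-dimethoxy-6-propylbenzoyl chloride F3. F3 is then combined with 12, K2CO3 (1 equiv) and catalytic DMAP in MeCN. Under base the non-chelated, more acidic C4 hydroxyl is deprotonated first and should be acylated on oxygen only.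

**Step 3.** The C4 phenol may be benzylated alongside the carboxylate, or the acid may decarboxylate during handling in DMF. The fallback avoids any alkylating agent; it sets out from 10 and returns at 12. Acetone with TFAA and TFA at 0 °C → rt should tie the carboxyl and the C2 hydroxyl of 10 into 7-hydroxy-2,2-dimethyl-5-pentyl-4H-1,3-benzodioxin-4-one F4 (the same compound as A1). Benzyl alkoxide (BnOH, NaH, THF, warm) should then open the dioxinone at the carbonyl and give 12 by transesterification.

**Step 1.** Over-iodination, or partial attack between the two methoxy groups, may give mixtures that are tedious to separate. The isomer iodinated between the methoxy groups cannot form an aryne, so small amounts would only lower the yield of step 2. The fallback changes the halogen pair; it sets out from 1 and rejoins the route inside step 2 at 5. Bromination with NBS in MeCN, a milder and cleaner monohalogenation, should give 1,2-dibromo-3,5-dimethoxybenzene F5. Bromine–magnesium exchange with iPrMgCl·LiCl (1.0 equiv, THF, −15 °C) is expected at the bromine next to the methoxy and would give 5. Exchange at the other bromine would lead, after loss of bromide, to the same aryne 6, so the site of exchange does not matter. Reagent 3 is then added, and warming, carboxylation with 4 and work-up follow as in step 2.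

## Further compounds

F1 | step 2 | 1,3-dimethoxy-5-propylbenzene | CCCc1cc(OC)cc(OC)c1
F2 | step 2 | 2,4-dimethoxy-6-propylbenzaldehyde | CCCc1cc(OC)cc(OC)c1C=O
F3 | step 4 | 2,4-dimethoxy-6-propylbenzoyl chloride | CCCc1cc(OC)cc(OC)c1C(=O)Cl
F4 | step 3 | 7-hydroxy-2,2-dimethyl-5-pentyl-4H-1,3-benzodioxin-4-one | CCCCCc1cc(O)cc2OC(C)(C)OC(=O)c12
F5 | step 1 | 1,2-dibromo-3,5-dimethoxybenzene | COc1cc(Br)c(Br)c(OC)c1
A1 | alternative 1 | 7-hydroxy-2,2-dimethyl-5-pentyl-4H-1,3-benzodioxin-4-one | CCCCCc1cc(O)cc2OC(C)(C)OC(=O)c12
A2 | alternative 1 | 2,2-dimethyl-6-(2,4-dioxononyl)-4H-1,3-dioxin-4-one | CCCCCC(=O)CC(=O)CC1=CC(=O)OC(C)(C)O1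
A3 | alternative 2 | 2,2-dimethyl-4-oxo-5-pentyl-4H-1,3-benzodioxin-7-yl 2,4-dihydroxy-6-propylbenzoate | CCCc1cc(O)cc(O)c1C(=O)Oc1cc(CCCCC)c2C(=O)OC(C)(C)Oc2c1
A4 | alternative 2 | 2,2-dimethyl-6-(2,4-dioxoheptyl)-4H-1,3-dioxin-4-one | CCCC(=O)CC(=O)CC1=CC(=O)OC(C)(C)O1
A5 | alternative 2 | 3,5,7-trioxodec-1-en-1-one (acylketene) | CCCC(=O)CC(=O)CC(=O)C=C=O
A6 | alternative 3 | 2,2-dimethyl-4-oxo-5-pentyl-4H-1,3-benzodioxin-7-yl 4-hydroxy-2-methoxy-6-propylbenzoate | CCCc1cc(O)cc(OC)c1C(=O)Oc1cc(CCCCC)c2C(=O)OC(C)(C)Oc2c1
A7 | alternative 3 | 2,2-dimethyl-4-oxo-5-pentyl-4H-1,3-benzodioxin-7-yl hex-2-ynoate | CCCC#CC(=O)Oc1cc(CCCCC)c2C(=O)OC(C)(C)Oc2c1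
A8 | alternative 3 | 1,1-dimethoxy-3-(trimethylsilyloxy)buta-1,3-diene | COC(OC)=CC(=C)O[Si](C)(C)C
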